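**Retrosynthetic overview**
1. C5–OH ⇒ C5–H: the chelated 5-hydroxyl is the last bond made, by C4-carbonyl-directed peri C–H oxygenation of the 5-unsubstituted flavone (C–O bond, key step).
2. Ring C ⇒ O1–C2 cyclodehydration of an o-hydroxyaryl 2-methoxy-1,3-diketone; the same acid treatment frees the 4'-OH from its benzyl ether.
3. Diketone ⇒ ring A ω-methoxy ketone + ring B aroyl chloride; the 3-OMe arrives with the methoxyacetyl unit.
4. Ring A ketone ⇒ 2,3,4-trimethoxyphenol + methoxyacetyl chloride (ortho-Fries); the phenol ⇒ 2,3,4-trimethoxybenzaldehyde by Dakin oxidation (C–O).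
5. Ring order: rings A and B are bought as benzene rings; ring C (the pyranone) is the only ring built (step 3); ring A receives its fifth oxygen afterwards (step 4).

Assumption: the target has no stereocentre (it is achiral), so "single enantiomer" is taken as the one constitution drawn and no step has to set or protect configuration.

**Route**

Step 1
Reactants: 1 2,3,4-trimethoxybenzaldehyde
Product: 3 2,3,4-trimethoxyphenol, via aryl formate 2 (not isolated)
Conditions: 30% aq. H2O2 (1.3 equiv), H2SO4 (cat.), MeOH, rt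
Reagents that add atoms: hydrogen peroxide, OO
Why: Dakin oxidation (acid-catalysed Baeyer–Villiger type): the aryl group carrying ortho- and para-methoxy donors migrates to oxygen, and formate 2 is methanolysed in the same pot; no stereocentre is involved.

Step 2
Reactants: 3 2,3,4-trimethoxyphenol; 4 methoxyacetyl chloride
Product: 6 1-(2-hydroxy-3,4,5-trimethoxyphenyl)-2-methoxyethan-1-one, via aryl methoxyacetate 5 (not isolated)
Conditions: BF3·OEt2 (3 equiv), 0 → 85 °C; then H2O
Reagents that add atoms: none
Why: O-acylation followed by ortho-Fries rearrangement: the para position is blocked by OMe, C6 is the only open ortho site (and is para to the 3-OMe), and the boron-chelated o-hydroxy ketone is the thermodynamic sink.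

Step 3
Reactants: 6 1-(2-hydroxy-3,4,5-trimethoxyphenyl)-2-methoxyethan-1-one; 7 4-(benzyloxy)-2-methoxybenzoic acid
Product: 11 2-(4-hydroxy-2-methoxyphenyl)-3,6,7,8-tetramethoxy-4H-chromen-4-one, via acid chloride 8 (not isolated), via diketone 9 (not isolated), via benzyl ether 10 (not isolated)
Conditions: a) 7, (COCl)2, DMF (cat.), CH2Cl2, rt, evaporate; b) 6, LiN(SiMe3)2 (3.3 equiv), THF, −78 °C, then 8, → rt, aq. HCl quench; c) crude 9, AcOH/conc. HCl (5:1), 90 °C
Reagents that add atoms: none
Why: Baker–Venkataraman-type C-aroylation of the phenoxide–enolate dianion gives diketone 9, acid cyclodehydration closes ring C through the O1–C2 bond, and HCl/AcOH acidolysis removes the aryl benzyl ether while the methyl ethers (none of them peri to the carbonyl) stay; no stereocentre is formed.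

Step 4
Reactants: 11 2-(4-hydroxy-2-methoxyphenyl)-3,6,7,8-tetramethoxy-4H-chromen-4-one
Product: 14 5,4'-dihydroxy-3,6,7,8,2'-pentamethoxyflavone, via mono(trifluoroacetate) 12 (not isolated), via bis(trifluoroacetate) 13 (not isolated)
Conditions: (CF3CO)2O/CF3CO2H (1:3), rt, 30 min; then [RuCl2(p-cymene)]2 (5 mol%), PhI(OCOCF3)2 (1.5 equiv), 80 °C; then Me2S, MeOH, rt
Reagents that add atoms: phenyliodine bis(trifluoroacetate), O=C(OI(OC(=O)C(F)(F)F)c1ccccc1)C(F)(F)F; trifluoroacetic acid, OC(=O)C(F)(F)F (the C5 oxygen is a trifluoroacetate oxygen, and the carboxylate ligands exchange with the medium)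
Why: Proposed new method: carbonyl-directed peri C5–H oxygenation of a fully substituted flavonol ether — divalent ruthenium (as its trifluoroacetate, formed from [RuCl2(p-cymene)]2 in the medium) binds the C4 carbonyl oxygen, carboxylate-assisted metalation of the only C–H within reach (C5, electron-rich through the 6-OMe) gives a five-membered ruthenacycle, the trivalent iodine oxidant takes it to tetravalent ruthenium, and C–O reductive elimination gives the 5-trifluoroacetate 13, which, like the 4'-trifluoroacetate 12 formed beforehand, is too electron-poor to be over-oxidised and is methanolysed to the chelated 5-OH after the oxidant is quenched; the closest known reaction type is ketone-directed ortho C–H hydroxylation of aryl ketones and simple chromones or flavones with ruthenium–arene catalysts in CF3CO2H/(CF3CO)2O, not yet shown for a peri C–H flanked by a methoxy group in a penta-oxygenated 3-methoxyflavone or with a phenol masked in situ; no stereocentre is formed.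

**Compound list**
1 | 2,3,4-trimethoxybenzaldehyde | COc1ccc(C=O)c(OC)c1OC | starting material
2 | 2,3,4-trimethoxyphenyl formate | COc1ccc(OC=O)c(OC)c1OC | intermediate
3 | 2,3,4-trimethoxyphenol | COc1ccc(O)c(OC)c1OC | intermediate
4 | methoxyacetyl chloride | COCC(Cl)=O | starting material
5 | 2,3,4-trimethoxyphenyl methoxyacetate | COCC(=O)Oc1ccc(OC)c(OC)c1OC | intermediate
6 | 1-(2-hydroxy-3,4,5-trimethoxyphenyl)-2-methoxyethan-1-one | COCC(=O)c1cc(OC)c(OC)c(OC)c1O | intermediate
7 | 4-(benzyloxy)-2-methoxybenzoic acid | COc1cc(OCc2ccccc2)ccc1C(O)=O | starting material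
8 | 4-(benzyloxy)-2-methoxybenzoyl chloride | COc1cc(OCc2ccccc2)ccc1C(Cl)=O | intermediate
9 | 1-[4-(benzyloxy)-2-methoxyphenyl]-3-(2-hydroxy-3,4,5-trimethoxyphenyl)-2-methoxypropane-1,3-dione | COC(C(=O)c1ccc(OCc2ccccc2)cc1OC)C(=O)c1cc(OC)c(OC)c(OC)c1O | intermediate
10 | 2-[4-(benzyloxy)-2-methoxyphenyl]-3,6,7,8-tetramethoxy-4H-chromen-4-one | COc1cc(OCc2ccccc2)ccc1-c1oc2c(OC)c(OC)c(OC)cc2c(=O)c1OC | intermediate
11 | 2-(4-hydroxy-2-methoxyphenyl)-3,6,7,8-tetramethoxy-4H-chromen-4-one (4'-hydroxy-3,6,7,8,2'-pentamethoxyflavone) | COc1cc(O)ccc1-c1oc2c(OC)c(OC)c(OC)cc2c(=O)c1OC | intermediate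
12 | 3-methoxy-4-(3,6,7,8-tetramethoxy-4-oxo-4H-chromen-2-yl)phenyl trifluoroacetate | COc1cc(OC(=O)C(F)(F)F)ccc1-c1oc2c(OC)c(OC)c(OC)cc2c(=O)c1OC | intermediate
13 | 2-[2-methoxy-4-(trifluoroacetoxy)phenyl]-3,6,7,8-tetramethoxy-4-oxo-4H-chromen-5-yl trifluoroacetate | COc1cc(OC(=O)C(F)(F)F)ccc1-c1oc2c(OC)c(OC)c(OC)c(OC(=O)C(F)(F)F)c2c(=O)c1OC | intermediate
14 | 5,4'-dihydroxy-3,6,7,8,2'-pentamethoxyflavone (5-hydroxy-2-(4-hydroxy-2-methoxyphenyl)-3,6,7,8-tetramethoxy-4H-chromen-4-one) | COc1cc(O)ccc1-c1oc2c(OC)c(OC)c(OC)c(O)c2c(=O)c1OC | target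

**Totals and risks**

Total step count: 4 (isolated: 3, 6, 11, 14). Longest linear sequence: 4 steps (1 → 3 → 6 → 11 → 14); acid 7 enters in step 3 without steps of its own. Phenol 3 is itself a catalogue compound at a higher price; the count starts from the cheap aldehyde 1.

Steps most likely to fail:

Step 4 (proposed new C–H hydroxylation). The risks are slow metalation next to the 6-OMe, oxidation of the electron-rich ring A by the iodane, and quinone formation from the product if oxidant survives into the methanolysis. The fallback uses known chemistry and puts the fifth ring A oxygen in before ring C is closed; it sets out from 6 and comes back at 14. Ring bromination of 6 at its only free aromatic position (NBS, MeCN, 0 °C) gives 1-(2-bromo-6-hydroxy-3,4,5-trimethoxyphenyl)-2-methoxyethan-1-one F1. Ullmann-type methoxylation (NaOMe, CuBr cat., DMF/MeOH, 110 °C) gives 1-(2-hydroxy-3,4,5,6-tetramethoxyphenyl)-2-methoxyethan-1-one F2. C-aroylation with 8 under the conditions of step 3 b) gives 1-[4-(benzyloxy)-2-methoxyphenyl]-3-(2-hydroxy-3,4,5,6-tetramethoxyphenyl)-2-methoxypropane-1,3-dione F3. Cyclodehydration (H2SO4 cat., AcOH, 60 °C) gives 2-[4-(benzyloxy)-2-methoxyphenyl]-3,5,6,7,8-pentamethoxy-4H-chromen-4-one F4. BCl3 (CH2Cl2, −78 → 0 °C) then cleaves the chelated 5-OMe and the benzyl ether to give 14.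

Step 3 (three events telescoped). The risks are O- versus C-acylation of the dianion by the electron-rich, ortho-substituted aroyl chloride, and C-benzylation of ring B during the acid debenzylation. The fallback sets out from 6 and 8 and comes back at 11. O-Aroylation (pyridine, DMAP, rt) gives the isolable ester 2,3,4-trimethoxy-6-(2-methoxyacetyl)phenyl 4-(benzyloxy)-2-methoxybenzoate F5. Intramolecular Baker–Venkataraman rearrangement (KOH, pyridine, 50 °C) gives 9. Mild cyclodehydration (H2SO4 cat., AcOH, 60 °C) is stopped at the isolated benzyl ether 10, and the benzyl group is removed by hydrogenolysis (H2, 10% Pd/C, EtOAc/MeOH, rt) to give 11.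

Step 2 (Fries step). The risks are a sluggish methoxyacetyl migration, attack at C5, and loss of the 2-OMe next to the boron-bound phenol. The fallback sets out from 3 and comes back at 6. O-Methylation (MeI, K2CO3, acetone) gives 1,2,3,4-tetramethoxybenzene F6, whose two open positions are equivalent. Friedel–Crafts acylation with 4 (AlCl3, 2.5 equiv, CH2Cl2, 0 °C → rt) gives 2-methoxy-1-(2,3,4,5-tetramethoxyphenyl)ethan-1-one F7. The excess AlCl3 cleaves the one methoxy group ortho to the carbonyl in the same pot through the six-membered chelate, giving 6.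

**Further compounds**
F1 | step 4 | 1-(2-bromo-6-hydroxy-3,4,5-trimethoxyphenyl)-2-methoxyethan-1-one | COCC(=O)c1c(Br)c(OC)c(OC)c(OC)c1O
F2 | step 4 | 1-(2-hydroxy-3,4,5,6-tetramethoxyphenyl)-2-methoxyethan-1-one | COCC(=O)c1c(OC)c(OC)c(OC)c(OC)c1O
F3 | step 4 | 1-[4-(benzyloxy)-2-methoxyphenyl]-3-(2-hydroxy-3,4,5,6-tetramethoxyphenyl)-2-methoxypropane-1,3-dione | COC(C(=O)c1ccc(OCc2ccccc2)cc1OC)C(=O)c1c(OC)c(OC)c(OC)c(OC)c1O
F4 | step 4 | 2-[4-(benzyloxy)-2-methoxyphenyl]-3,5,6,7,8-pentamethoxy-4H-chromen-4-one | COc1cc(OCc2ccccc2)ccc1-c1oc2c(OC)c(OC)c(OC)c(OC)c2c(=O)c1OC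
F5 | step 3 | 2,3,4-trimethoxy-6-(2-methoxyacetyl)phenyl 4-(benzyloxy)-2-methoxybenzoate | COCC(=O)c1cc(OC)c(OC)c(OC)c1OC(=O)c1ccc(OCc2ccccc2)cc1OC
F6 | step 2 | 1,2,3,4-tetramethoxybenzene | COc1ccc(OC)c(OC)c1OC
F7 | step 2 | 2-methoxy-1-(2,3,4,5-tetramethoxyphenyl)ethan-1-one | COCC(=O)c1cc(OC)c(OC)c(OC)c1OC
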